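**Convention:** terpenoid carbons carry eudesmane numbers (C1–C15), the benzylic carbon is C1′, and β is the face of the C10 methyl group.

## Retrosynthetic overview

1. Macrocarpal H ⇐ O-demethylation, double ortho-formylation and para C–H hydroxylation of a 2,6-dimethoxyphenyl group (from resorcinol) carried on a 1β-substituted β-eudesmol core.
2. C4 methylene ⇐ Wittig on the C4 ketone; C11 carbinol ⇐ methyl addition to a C7 acetyl group.
3. Ring B with its acetyl group ⇐ oxidative ring contraction (1,2-alkyl shift) of a methylcycloheptene ring that is closed by ring-closing metathesis.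
4. Metathesis precursor ⇐ conjugate addition/enolate allylation on a 4-substituted 3-methylcyclohexenone (ring A is the bought enone; sets C10).
5. C1–C1′ bond with both stereocentres ⇐ new catalytic asymmetric vinylogous benzylation of a silyl dienol ether. Ring order: ring A (bought) → seven-membered ring → contracted to ring B; arene tailored last.

## Route

Step 1
Reactants: 1 resorcinol (benzene-1,3-diol)
Product: 2 1,3-dimethoxybenzene
Conditions: MeI (2.5 equiv), K2CO3, acetone, reflux
Reagents that add atoms: iodomethane, CI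
Why: Williamson O-methylation (SN2) of both phenols gives the ether that directs the next metalation and survives to the last step; no stereocentre.

Step 2
Reactants: 2 1,3-dimethoxybenzene; 3 3-methylbutanal
Product: 5 rac-1-(2,6-dimethoxyphenyl)-3-methylbutan-1-ol, via (2,6-dimethoxyphenyl)lithium 4 (not isolated)
Conditions: n-BuLi, THF, 0 → 25 °C; 3, −78 °C; H2O
Reagents that add atoms: none
Why: Directed ortho-metalation between the two methoxy groups followed by 1,2-addition to the aldehyde; the carbinol centre is left racemic because it is erased by ionisation in step 4.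

Step 3
Reactants: 6 3-methylcyclohex-2-en-1-one
Product: 7 tert-butyldimethyl[(3-methylcyclohexa-1,3-dien-1-yl)oxy]silane
Conditions: TBSOTf, Et3N, CH2Cl2, 0 → 25 °C
Reagents that add atoms: tert-butyldimethylsilyl trifluoromethanesulfonate, CC(C)(C)[Si](C)(C)OS(=O)(=O)C(F)(F)F
Why: Soft enolisation under equilibrating conditions gives the thermodynamic, endocyclic extended (linear) silyl dienol ether, whose γ-carbon is the future C1.

Step 4
Reactants: 5 rac-1-(2,6-dimethoxyphenyl)-3-methylbutan-1-ol; 7 tert-butyldimethyl[(3-methylcyclohexa-1,3-dien-1-yl)oxy]silane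
Product: 9 (S)-4-[(S)-1-(2,6-dimethoxyphenyl)-3-methylbutyl]-3-methylcyclohex-2-en-1-one, via benzylic cation ion pair 8 (not isolated)
Conditions: 3,3′-bis(2,4,6-triisopropylphenyl)-1,1′-binaphthyl-2,2′-diyl N-triflylphosphoramide (5 mol %, the enantiomer that gives the (S,S)-enone), toluene, −40 °C
Reagents that add atoms: none
Why: Proposed new method: the strong chiral Brønsted acid ionises racemic 5 to the planar 2,6-dimethoxybenzylic cation 8 (enantioconvergent SN1), held as a contact ion pair in the chiral anion pocket, and the γ-carbon of 7 attacks one face through an open antiperiplanar transition state that sets C1 (S) and C1′ (S) together, the released water desilylating the oxocarbenium and returning the acid (catalyst antipode to be chosen by screening); the closest known reaction types are chiral-phosphoric-acid-catalysed additions to in situ ortho-quinone methides and racemic Lewis-acid SN1 vinylogous Mukaiyama benzylations of silyl dienol ethers.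

Step 5
Reactants: 9 (S)-4-[(S)-1-(2,6-dimethoxyphenyl)-3-methylbutyl]-3-methylcyclohex-2-en-1-one; 10 4-bromo-2-methylbut-1-ene; 11 3-bromoprop-1-ene
Product: 15 (3S,4S)-2-allyl-4-[(S)-1-(2,6-dimethoxyphenyl)-3-methylbutyl]-3-methyl-3-(3-methylbut-3-en-1-yl)cyclohexan-1-one (C2 epimers), via (3-methylbut-3-en-1-yl)magnesium bromide 12 (not isolated), via trimethylsilyl enol ether 13 (not isolated), via lithium enolate 14 (not isolated)
Conditions: 10, Mg, THF; 9, CuBr·SMe2 (10 mol %), TMSCl, HMPA, THF, −78 → −30 °C; volatiles removed; MeLi, THF, 0 °C; 11, HMPA, −78 → 0 °C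
Reagents that add atoms: none
Why: Copper-catalysed, TMSCl-accelerated conjugate addition occurs anti to the C1 side chain and creates the C10 quaternary centre (methyl cis to the side chain), and the regiodefined enolate is C-allylated at C5 (tandem conjugate addition–enolate alkylation; the C5 configuration is settled in step 7).

Step 6
Reactants: 15 (3S,4S)-2-allyl-4-[(S)-1-(2,6-dimethoxyphenyl)-3-methylbutyl]-3-methyl-3-(3-methylbut-3-en-1-yl)cyclohexan-1-one
Product: 16 (4S,4aS)-4-[(S)-1-(2,6-dimethoxyphenyl)-3-methylbutyl]-4a,7-dimethyl-2,3,4,4a,5,6,9,9a-octahydro-1H-benzo[7]annulen-1-one (9a epimers)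
Conditions: RuCl2(=CHPh)(PCy3)(H2IMes) (second-generation Grubbs catalyst, 5 mol %), toluene (5 mM), 80 °C
Reagents that add atoms: none
Why: Ring-closing olefin metathesis between the allyl group and the 1,1-disubstituted alkene closes the seven-membered ring with a trisubstituted C7=C11 alkene, driven by loss of ethene.

Step 7
Reactants: 16 (4S,4aS)-4-[(S)-1-(2,6-dimethoxyphenyl)-3-methylbutyl]-4a,7-dimethyl-2,3,4,4a,5,6,9,9a-octahydro-1H-benzo[7]annulen-1-one
Product: 19 7β-acetyl-1β-[(S)-1-(2,6-dimethoxyphenyl)-3-methylbutyl]-10β-methyl-5αH-decalin-4-one (trans-fused), via organothallium adduct 17 (not isolated), via dimethyl ketal 18 (not isolated)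
Conditions: Tl(NO3)3·3H2O (1.1 equiv), MeOH, 0 °C, 15 min; H2O, 25 °C, 1 h; NaHCO3 work-up; then NaOMe (cat.), MeOH, 25 °C
Reagents that add atoms: water, O
Why: Markovnikov oxythallation puts trivalent thallium on C7 and methoxide on C11, and loss of monovalent thallium drives the antiperiplanar 1,2-shift of ring carbon C8 from C11 to C7 (McKillop–Taylor oxidative ring contraction, a semipinacol-type shift), which contracts the seven-membered ring to ring B and turns C11 into the acetyl carbonyl; methoxide then equilibrates C5 and C7, both α to a carbonyl, to the trans-decalin with equatorial 7β-acetyl.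

Step 8
Reactants: 19 7β-acetyl-1β-[(S)-1-(2,6-dimethoxyphenyl)-3-methylbutyl]-10β-methyl-5αH-decalin-4-one
Product: 20 1β-[(S)-1-(2,6-dimethoxyphenyl)-3-methylbutyl]-11-hydroxy-15-nor-5α-eudesman-4-one
Conditions: MeMgBr (1.1 equiv), THF, −78 °C; H2O
Reagents that add atoms: methylmagnesium bromide, C[Mg]Br
Why: Chemoselective Grignard 1,2-addition to the unhindered equatorial methyl ketone, the C4 ketone being flanked by the ring fusion and shielded on its β-face by the 1,3-diaxial C10 methyl group; C7 is untouched.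

Step 9
Reactants: 20 1β-[(S)-1-(2,6-dimethoxyphenyl)-3-methylbutyl]-11-hydroxy-15-nor-5α-eudesman-4-one
Product: 22 1β-[(S)-1-(4-hydroxy-2,6-dimethoxyphenyl)-3-methylbutyl]-11-hydroxy-15-nor-5α-eudesman-4-one, via aryl pinacol boronate 21 (not isolated)
Conditions: [Ir(OMe)(cod)]2 (2 mol %), dtbpy (4 mol %), B2pin2, THF, 80 °C; then H2O2, NaOH aq, 0 °C
Reagents that add atoms: hydrogen peroxide, OO
Why: Sterically governed iridium-catalysed aromatic C–H borylation hits the only ring C–H without an ortho substituent (para to the side chain), and oxidation of the C–B bond gives the third phenolic oxygen.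

Step 10
Reactants: 22 1β-[(S)-1-(4-hydroxy-2,6-dimethoxyphenyl)-3-methylbutyl]-11-hydroxy-15-nor-5α-eudesman-4-one
Product: 23 1β-[(S)-1-(4-hydroxy-2,6-dimethoxyphenyl)-3-methylbutyl]-5α-eudesm-4(15)-en-11-ol
Conditions: Ph3PCH3Br (6 equiv), KOtBu (6 equiv), toluene, 100 °C
Reagents that add atoms: methyltriphenylphosphonium bromide, C[P+](c1ccccc1)(c1ccccc1)c1ccccc1.[Br-]
Why: Wittig methylenation of the hindered C4 ketone with excess ylide, which tolerates the phenoxide and tertiary alkoxide; the trans ring fusion is already the thermodynamic C5 epimer, so enolisation cannot scramble it.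

Step 11
Reactants: 23 1β-[(S)-1-(4-hydroxy-2,6-dimethoxyphenyl)-3-methylbutyl]-5α-eudesm-4(15)-en-11-ol
Product: 24 2-hydroxy-4,6-dimethoxy-5-[(S)-1-(11-hydroxy-5α-eudesm-4(15)-en-1β-yl)-3-methylbutyl]benzene-1,3-dicarbaldehyde
Conditions: MgCl2, Et3N, (CH2O)n (excess), THF, reflux; 1 M HCl work-up
Reagents that add atoms: paraformaldehyde (formaldehyde), C=O
Why: Magnesium-phenoxide-directed ortho-formylation (Casnati–Skattebøl; hydroxymethylation then hydride transfer to formaldehyde) at both positions ortho to the phenol, under basic conditions that spare the tertiary alcohol and the exocyclic alkene.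

Step 12
Reactants: 24 2-hydroxy-4,6-dimethoxy-5-[(S)-1-(11-hydroxy-5α-eudesm-4(15)-en-1β-yl)-3-methylbutyl]benzene-1,3-dicarbaldehyde
Product: 25 macrocarpal H
Conditions: NaSEt, DMF, 110 °C; 1 M HCl work-up
Reagents that add atoms: none
Why: SN2 O-demethylation by thiolate, favoured for methoxy groups ortho to a formyl group, frees the last two phenols without acid, so the tertiary alcohol, the exocyclic alkene and all stereocentres are untouched.

## Compound list

1 | resorcinol | Oc1cccc(O)c1 | starting material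
2 | 1,3-dimethoxybenzene | COc1cccc(OC)c1 | intermediate
3 | 3-methylbutanal | CC(C)CC=O | starting material
4 | (2,6-dimethoxyphenyl)lithium | [Li]c1c(OC)cccc1OC | intermediate
5 | rac-1-(2,6-dimethoxyphenyl)-3-methylbutan-1-ol | COc1cccc(OC)c1C(O)CC(C)C | intermediate
6 | 3-methylcyclohex-2-en-1-one | CC1=CC(=O)CCC1 | starting material
7 | tert-butyldimethyl[(3-methylcyclohexa-1,3-dien-1-yl)oxy]silane | CC1=CCCC(O[Si](C)(C)C(C)(C)C)=C1 | intermediate
8 | 1-(2,6-dimethoxyphenyl)-3-methylbutan-1-ylium (ion pair with the phosphoramide anion) | COc1cccc(OC)c1[CH+]CC(C)C | intermediate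
9 | (S)-4-[(S)-1-(2,6-dimethoxyphenyl)-3-methylbutyl]-3-methylcyclohex-2-en-1-one | O=C1CC[C@@H]([C@H](CC(C)C)c2c(OC)cccc2OC)C(C)=C1 | intermediate
10 | 4-bromo-2-methylbut-1-ene | C=C(C)CCBr | starting material
11 | 3-bromoprop-1-ene | C=CCBr | starting material
12 | (3-methylbut-3-en-1-yl)magnesium bromide | C=C(C)CC[Mg]Br | intermediate
13 | trimethylsilyl enol ether of the conjugate adduct (C4–O–Si, C4=C5) | C[Si](C)(C)OC1=C[C@@](C)(CCC(C)=C)[C@H]([C@H](CC(C)C)c2c(OC)cccc2OC)CC1 | intermediate
14 | corresponding lithium enolate | [Li]OC1=C[C@@](C)(CCC(C)=C)[C@H]([C@H](CC(C)C)c2c(OC)cccc2OC)CC1 | intermediate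
15 | (3S,4S)-2-allyl-4-[(S)-1-(2,6-dimethoxyphenyl)-3-methylbutyl]-3-methyl-3-(3-methylbut-3-en-1-yl)cyclohexan-1-one, C2 epimers | O=C1CC[C@@H]([C@H](CC(C)C)c2c(OC)cccc2OC)[C@](C)(CCC(C)=C)C1CC=C | intermediate
16 | (4S,4aS)-4-[(S)-1-(2,6-dimethoxyphenyl)-3-methylbutyl]-4a,7-dimethyl-2,3,4,4a,5,6,9,9a-octahydro-1H-benzo[7]annulen-1-one, 9a epimers | O=C1CC[C@@H]([C@H](CC(C)C)c2c(OC)cccc2OC)[C@]2(C)CCC(C)=CCC12 | intermediate
17 | oxythallation adduct (C7–Tl(ONO2)2, C11–OMe) of 16 | O=C1CC[C@@H]([C@H](CC(C)C)c2c(OC)cccc2OC)[C@]2(C)CCC(C)(OC)C([Tl](O[N+](=O)[O-])O[N+](=O)[O-])CC12 | intermediate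
18 | ring-contracted decalin-4-one with a C7 1,1-dimethoxyethyl group (C5, C7 epimers) | O=C1CC[C@@H]([C@H](CC(C)C)c2c(OC)cccc2OC)[C@]2(C)CCC(C(C)(OC)OC)CC12 | intermediate
19 | 7β-acetyl-1β-[(S)-1-(2,6-dimethoxyphenyl)-3-methylbutyl]-10β-methyl-5αH-decalin-4-one | O=C1CC[C@@H]([C@H](CC(C)C)c2c(OC)cccc2OC)[C@]2(C)CC[C@@H](C(C)=O)C[C@@H]12 | intermediate
20 | 1β-[(S)-1-(2,6-dimethoxyphenyl)-3-methylbutyl]-11-hydroxy-15-nor-5α-eudesman-4-one | O=C1CC[C@@H]([C@H](CC(C)C)c2c(OC)cccc2OC)[C@]2(C)CC[C@@H](C(C)(C)O)C[C@@H]12 | intermediate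
21 | 4-(pinacolboryl)aryl derivative of 20 | O=C1CC[C@@H]([C@H](CC(C)C)c2c(OC)cc(B3OC(C)(C)C(C)(C)O3)cc2OC)[C@]2(C)CC[C@@H](C(C)(C)O)C[C@@H]12 | intermediate
22 | 1β-[(S)-1-(4-hydroxy-2,6-dimethoxyphenyl)-3-methylbutyl]-11-hydroxy-15-nor-5α-eudesman-4-one | O=C1CC[C@@H]([C@H](CC(C)C)c2c(OC)cc(O)cc2OC)[C@]2(C)CC[C@@H](C(C)(C)O)C[C@@H]12 | intermediate
23 | 1β-[(S)-1-(4-hydroxy-2,6-dimethoxyphenyl)-3-methylbutyl]-5α-eudesm-4(15)-en-11-ol | C=C1CC[C@@H]([C@H](CC(C)C)c2c(OC)cc(O)cc2OC)[C@]2(C)CC[C@@H](C(C)(C)O)C[C@@H]12 | intermediate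
24 | 2-hydroxy-4,6-dimethoxy-5-[(S)-1-(11-hydroxy-5α-eudesm-4(15)-en-1β-yl)-3-methylbutyl]benzene-1,3-dicarbaldehyde | C=C1CC[C@@H]([C@H](CC(C)C)c2c(OC)c(C=O)c(O)c(C=O)c2OC)[C@]2(C)CC[C@@H](C(C)(C)O)C[C@@H]12 | intermediate
25 | macrocarpal H | C=C1CC[C@@H]([C@H](CC(C)C)c2c(O)c(C=O)c(O)c(C=O)c2O)[C@]2(C)CC[C@@H](C(C)(C)O)C[C@@H]12 | target

## Step count and risks

Total steps: 12. Longest linear sequence: 11 (steps 1, 2 and 4–12 from resorcinol; step 3 is a one-step branch).

Steps most likely to fail: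

**Step 4 (new asymmetric vinylogous benzylation).** Regiochemistry (γ against α), simple diastereoselection and enantiocontrol are all unproven. The fallback uses known chromium-arene chemistry; it sets out from 5 (and uses 7) and returns at 9. Dess–Martin oxidation of 5 gives 1-(2,6-dimethoxyphenyl)-3-methylbutan-1-one F1. Corey–Bakshi–Shibata reduction ((S)-Me-CBS oxazaborolidine, BH3·SMe2) gives (R)-1-(2,6-dimethoxyphenyl)-3-methylbutan-1-ol F2. Heating with Cr(CO)6 in Bu2O/THF gives its η6-arene tricarbonylchromium complex F3 (zerovalent chromium). HBF4·OEt2 in CH2Cl2 at −78 °C ionises F3 anti to the metal to the configurationally stable chromium-stabilised benzylic cation tetrafluoroborate F4. Dienol ether 7 captures F4 at its γ-carbon, again anti to chromium, so C1′ is formed with net retention; C1 rests on simple diastereoselection and the epimer is removed by chromatography. This gives the tricarbonylchromium complex of the enone F5, and air and light strip the metal and return 9.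

**Step 8 (chemoselective methyl addition to one of two ketones).** The selectivity rests on sterics alone. The fallback masks the acetyl group and reverses the order of olefination and methyl addition; it sets out from 16 and returns at 23. The thallium step is run in MeOH and quenched with NaHCO3 without aqueous acid, so that ketal 18 is isolated with its C4 ketone free, and C5 is equilibrated with NaOMe. Wittig methylenation (Ph3PCH3Br, KOtBu) gives the methylene dimethyl ketal F6. PPTS in wet acetone followed by K2CO3 in MeOH gives the 7β-acetyl methylene compound F7, with C7 equilibrated to the equatorial epimer. MeMgBr gives the tertiary alcohol with a 2,6-dimethoxyphenyl group F8. Iridium-catalysed borylation as in step 9 gives the aryl pinacol boronate F9, and H2O2/NaOH oxidation returns 23.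

**Step 11 (double ortho-formylation).** The second formylation of the magnesium-chelated salicylaldehyde may stall. The fallback installs the carbons at the alcohol oxidation level; it sets out from 23 and returns at 24. Aqueous formaldehyde with NaOH (Lederer–Manasse hydroxymethylation) gives the 3,5-bis(hydroxymethyl)-4-hydroxy-2,6-dimethoxyphenyl compound F10, and MnO2 in CH2Cl2 oxidises both benzylic alcohols to give 24.

Further compounds
F1 | step 4 | 1-(2,6-dimethoxyphenyl)-3-methylbutan-1-one | COc1cccc(OC)c1C(=O)CC(C)C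
F2 | step 4 | (R)-1-(2,6-dimethoxyphenyl)-3-methylbutan-1-ol | O[C@H](CC(C)C)c1c(OC)cccc1OC
F3 | step 4 | tricarbonyl[η6-(R)-1-(2,6-dimethoxyphenyl)-3-methylbutan-1-ol]chromium | O[C@H](CC(C)C)c1c(OC)cccc1OC.[C-]#[O+].[C-]#[O+].[C-]#[O+].[Cr]
F4 | step 4 | tricarbonylchromium-complexed 1-(2,6-dimethoxyphenyl)-3-methylbutan-1-ylium tetrafluoroborate | COc1cccc(OC)c1[CH+]CC(C)C.[C-]#[O+].[C-]#[O+].[C-]#[O+].[Cr].F[B-](F)(F)F
F5 | step 4 | tricarbonylchromium η6-arene complex of 9 | O=C1CC[C@@H]([C@H](CC(C)C)c2c(OC)cccc2OC)C(C)=C1.[C-]#[O+].[C-]#[O+].[C-]#[O+].[Cr]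
F6 | step 8 | 1β-[(S)-1-(2,6-dimethoxyphenyl)-3-methylbutyl]-7-(1,1-dimethoxyethyl)-10β-methyl-4-methylene-5αH-decalin | C=C1CC[C@@H]([C@H](CC(C)C)c2c(OC)cccc2OC)[C@]2(C)CCC(C(C)(OC)OC)C[C@@H]12
F7 | step 8 | 7β-acetyl-1β-[(S)-1-(2,6-dimethoxyphenyl)-3-methylbutyl]-10β-methyl-4-methylene-5αH-decalin | C=C1CC[C@@H]([C@H](CC(C)C)c2c(OC)cccc2OC)[C@]2(C)CC[C@@H](C(C)=O)C[C@@H]12
F8 | step 8 | 1β-[(S)-1-(2,6-dimethoxyphenyl)-3-methylbutyl]-5α-eudesm-4(15)-en-11-ol | C=C1CC[C@@H]([C@H](CC(C)C)c2c(OC)cccc2OC)[C@]2(C)CC[C@@H](C(C)(C)O)C[C@@H]12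
F9 | step 8 | 4-(pinacolboryl)aryl derivative of F8 | C=C1CC[C@@H]([C@H](CC(C)C)c2c(OC)cc(B3OC(C)(C)C(C)(C)O3)cc2OC)[C@]2(C)CC[C@@H](C(C)(C)O)C[C@@H]12
F10 | step 11 | 1β-{(S)-1-[4-hydroxy-3,5-bis(hydroxymethyl)-2,6-dimethoxyphenyl]-3-methylbutyl}-5α-eudesm-4(15)-en-11-ol | C=C1CC[C@@H]([C@H](CC(C)C)c2c(OC)c(CO)c(O)c(CO)c2OC)[C@]2(C)CC[C@@H](C(C)(C)O)C[C@@H]12
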